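Sauriol B is the linear chain ring A–C7–C8–C8'–C7'–ring B. Its adjacent carbons C8 and C8' each bear a one-carbon branch (C9, C9') in a threo 8R,8'R relation. An E-configured C8=C8' alkene acquires exactly this pattern when both branches are delivered to the same face. Everything rests on cutting C8–C9 and C8'–C9' together. In one flask the alkene is diborated on one face, a CH2 is slipped into each C–B bond with retention, and oxidation gives the (2R,3R)-1,4-diol. This makes two C–C bonds and both stereocentres at once. The precursor is the tribenzyl-protected (E)-1,4-diarylbut-2-ene with rings A and B already differentiated. Deoxygenation and hydrogenolysis finish the synthesis.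

Key step: step 7

Remark on numbering: C7/C7' are the benzylic CH2 groups, C8/C8' the methines and C9/C9' the branch carbons. Ring A is 3,4-dihydroxy-5-methoxyphenyl and ring B is 4-hydroxy-3,5-dimethoxyphenyl.

Assumption: (S)-QUINAP is taken as the ligand antipode that leads to the 8R,8'R series. The sense of induction is to be confirmed at the bis-mesylate stage (X-ray, anomalous dispersion of sulfur), and the equally available (R)-QUINAP replaces it if the sense proves opposite.

Step 1
Reactants: 1 4-allyl-2,6-dimethoxyphenol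
Product: 2 5-allyl-2-(benzyloxy)-1,3-dimethoxybenzene
Conditions: BnBr, K2CO3, DMF, 50 °C
Reagents that add atoms: benzyl bromide, BrCc1ccccc1
Why: Williamson ether synthesis, in which the phenoxide formed by K2CO3 displaces bromide from benzyl bromide by SN2 and the mild base leaves the allyl group out of conjugation.

Step 2
Reactants: 2 5-allyl-2-(benzyloxy)-1,3-dimethoxybenzene; 3 (Z)-but-2-ene-1,4-diyl diacetate (3 equiv)
Product: 4 (E)-4-[4-(benzyloxy)-3,5-dimethoxyphenyl]but-2-en-1-yl acetate
Conditions: second-generation Grubbs catalyst RuCl2(=CHPh)(PCy3)(SIMes) (3 mol %), 1,4-benzoquinone (10 mol %), CH2Cl2, 40 °C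
Reagents that add atoms: none
Why: Olefin cross-metathesis of a terminal allylarene with an excess of a symmetrical internal allylic diacetate is a selective pairing that favours the E-alkene under thermodynamic control, benzoquinone suppresses ruthenium hydride-induced allyl-to-propenyl migration, and residual Z isomer is tolerable because step 6 runs through an equilibrating allylpalladium species.

Step 3
Reactants: 5 5-bromo-2-hydroxy-3-methoxybenzaldehyde
Product: 7 5-bromo-3-methoxybenzene-1,2-diol, via aryl formate 6 (not isolated)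
Conditions: H2O2 (30% aq), NaOH (aq), N2, 0 °C → rt; then HCl
Reagents that add atoms: hydrogen peroxide, OO
Why: Dakin oxidation, in which hydroperoxide adds to the ortho-hydroxybenzaldehyde, the electron-rich aryl group migrates to oxygen to give formate 6 and hydroxide cleaves it, so the new phenol sits exactly at the former formyl carbon and the oxygenation pattern of ring A is fixed without any selective ether cleavage.

Step 4
Reactants: 7 5-bromo-3-methoxybenzene-1,2-diol
Product: 8 1,2-bis(benzyloxy)-5-bromo-3-methoxybenzene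
Conditions: BnBr (2.3 equiv), K2CO3, DMF, N2, 60 °C
Reagents that add atoms: benzyl bromide, BrCc1ccccc1
Why: Double Williamson ether synthesis on both catechol oxygens, run under nitrogen because the catecholate is sensitive to air, with the aryl bromide inert to these conditions.

Step 5
Reactants: 8 1,2-bis(benzyloxy)-5-bromo-3-methoxybenzene
Product: 11 [3,4-bis(benzyloxy)-5-methoxyphenyl]boronic acid, via aryllithium 9 (not isolated), via lithium aryltriisopropoxyborate 10 (not isolated)
Conditions: n-BuLi, THF, −78 °C; B(OiPr)3, −78 °C → rt; 1 M HCl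
Reagents that add atoms: triisopropyl borate, CC(C)OB(OC(C)C)OC(C)C; water, O; n-butyllithium, [Li]CCCC (lithium only in 9 and 10)
Why: Bromine–lithium exchange at −78 °C outruns benzylic deprotonation, aryllithium 9 is trapped by the borate ester as ate complex 10, and acid hydrolysis releases the boronic acid (standard lithiation–borylation of an aryl bromide).

Step 6
Reactants: 4 (E)-4-[4-(benzyloxy)-3,5-dimethoxyphenyl]but-2-en-1-yl acetate; 11 [3,4-bis(benzyloxy)-5-methoxyphenyl]boronic acid (1.3 equiv)
Product: 12 (E)-1-[3,4-bis(benzyloxy)-5-methoxyphenyl]-4-[4-(benzyloxy)-3,5-dimethoxyphenyl]but-2-ene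
Conditions: Pd(PPh3)4 (5 mol %), K2CO3, THF–H2O (10:1), 60 °C
Reagents that add atoms: none
Why: Allylic Suzuki–Miyaura arylation (Tsuji–Trost ionisation followed by transmetalation), in which zerovalent palladium ionises the acetate to the more stable syn η3-allyl complex, the aryl group passes from boron to palladium and reductive elimination at the unsubstituted allyl terminus gives the linear E-alkene, any Z-acetate converging on the same complex by η3–η1–η3 equilibration.

Step 7
Reactants: 12 (E)-1-[3,4-bis(benzyloxy)-5-methoxyphenyl]-4-[4-(benzyloxy)-3,5-dimethoxyphenyl]but-2-ene; 13 bis(catecholato)diboron (1.1 equiv)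
Product: 17 (2R,3R)-2-[3,4-bis(benzyloxy)-5-methoxybenzyl]-3-[4-(benzyloxy)-3,5-dimethoxybenzyl]butane-1,4-diol, via threo 1,2-bis(catecholboronate) 14 (not isolated), via bis(chloromethyl) ate complex 15 (not isolated), via homologated 1,4-bis(catecholboronate) 16 (not isolated)
Conditions: Rh(acac)(nbd) (5 mol %), (S)-QUINAP (5 mol %), THF, rt; then BrCH2Cl (4 equiv), n-BuLi (3.5 equiv), −78 °C → rt; then NaOH (3 M aq), H2O2 (30% aq), 0 °C → rt
Reagents that add atoms: bromochloromethane, ClCBr; hydrogen peroxide, OO; n-butyllithium, [Li]CCCC (lithium only in 15)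
Why: The monovalent rhodium–QUINAP complex cleaves the B–B bond of 13 by oxidative addition to a trivalent bis(boryl)rhodium species, alkene 12 binds through one enantiotopic face and inserts into a Rh–B bond, and C–B reductive elimination with retention completes a suprafacial delivery of both boryl groups (14). Chloromethyllithium, generated beside the boronate from BrCH2Cl and n-BuLi at −78 °C, adds to each Lewis-acidic boron to give 15, and on warming C8 and C8' shift from boron to the CH2 carbon as chloride leaves, with retention at the migrating carbon (Matteson homologation, forming C8–C9 and C8'–C9' in 16), after which hydroperoxide turns both primary C–B bonds into C–OH. The closest known reaction type is the rhodium–QUINAP enantioselective diboration of internal E-alkenes run in one flask with chloromethyllithium homologation and oxidation to 2,3-disubstituted butane-1,4-diols, and no ring is closed. The absolute configuration at C8 and C8' is fixed by the alkene face that the P,N ligand exposes to rhodium, and their threo relation by the E geometry of 12 combined with syn addition and two retentive migrations. Only facial selectivity is required, because both C–B bonds meet the same fate and no regiochemical choice arises, and the alkene is flanked by two unbranched CH2 groups, the steric profile this catalyst handles best. Chemoselectivity rests on the three benzyl ethers, which remove every acidic O–H that would quench the carbenoid or exchange with 13, and over-homologation is limited because the carbenoid decomposes below the temperature at which migration regenerates tricoordinate boron.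

Step 8
Reactants: 17 (2R,3R)-2-[3,4-bis(benzyloxy)-5-methoxybenzyl]-3-[4-(benzyloxy)-3,5-dimethoxybenzyl]butane-1,4-diol
Product: 18 (2R,3R)-2-[3,4-bis(benzyloxy)-5-methoxybenzyl]-3-[4-(benzyloxy)-3,5-dimethoxybenzyl]butane-1,4-diyl dimethanesulfonate
Conditions: MsCl (3 equiv), Et3N (4 equiv), CH2Cl2, −10 → 0 °C
Reagents that add atoms: methanesulfonyl chloride, CS(=O)(=O)Cl
Why: O-Mesylation through sulfene (from MsCl and Et3N) is fast at low temperature, so both primary hydroxyls should be capped before a monomesylate can close to a cyclic ether, and the stereocentres one carbon away are not touched.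

Step 9
Reactants: 18 (2R,3R)-2-[3,4-bis(benzyloxy)-5-methoxybenzyl]-3-[4-(benzyloxy)-3,5-dimethoxybenzyl]butane-1,4-diyl dimethanesulfonate
Product: 19 (2R,3R)-1-[3,4-bis(benzyloxy)-5-methoxyphenyl]-4-[4-(benzyloxy)-3,5-dimethoxyphenyl]-2,3-dimethylbutane
Conditions: LiAlH4, THF, 0 → 60 °C
Reagents that add atoms: none
Why: SN2 displacement of primary mesylates by hydride, the customary deoxygenation of 2,3-dibenzylbutane-1,4-diols in lignan chemistry, turns C9 and C9' into methyl groups while aryl benzyl and methyl ethers are inert and C8 and C8' keep their geometry (descriptors stay R,R).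

Step 10
Reactants: 19 (2R,3R)-1-[3,4-bis(benzyloxy)-5-methoxyphenyl]-4-[4-(benzyloxy)-3,5-dimethoxyphenyl]-2,3-dimethylbutane
Product: 20 sauriol B, 5-[(2R,3R)-4-(4-hydroxy-3,5-dimethoxyphenyl)-2,3-dimethylbutyl]-3-methoxybenzene-1,2-diol
Conditions: H2 (1 atm), 10% Pd/C, degassed EtOAc–MeOH, rt
Reagents that add atoms: none
Why: Catalytic hydrogenolysis cleaves the three benzylic C–O bonds under neutral conditions, whereas the aryl methyl ethers, the saturated chain and its two non-epimerisable stereocentres are unaffected.

Compound list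
1 | 4-allyl-2,6-dimethoxyphenol | C=CCc1cc(OC)c(O)c(OC)c1 | starting material
2 | 5-allyl-2-(benzyloxy)-1,3-dimethoxybenzene | C=CCc1cc(OC)c(OCc2ccccc2)c(OC)c1 | intermediate
3 | (Z)-but-2-ene-1,4-diyl diacetate | CC(=O)OC/C=C\COC(C)=O | starting material
4 | (E)-4-[4-(benzyloxy)-3,5-dimethoxyphenyl]but-2-en-1-yl acetate | CC(=O)OC/C=C/Cc1cc(OC)c(OCc2ccccc2)c(OC)c1 | intermediate
5 | 5-bromo-2-hydroxy-3-methoxybenzaldehyde | COc1cc(Br)cc(C=O)c1O | starting material
6 | 5-bromo-2-hydroxy-3-methoxyphenyl formate (not isolated) | COc1cc(Br)cc(OC=O)c1O | intermediate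
7 | 5-bromo-3-methoxybenzene-1,2-diol | COc1cc(Br)cc(O)c1O | intermediate
8 | 1,2-bis(benzyloxy)-5-bromo-3-methoxybenzene | COc1cc(Br)cc(OCc2ccccc2)c1OCc1ccccc1 | intermediate
9 | [3,4-bis(benzyloxy)-5-methoxyphenyl]lithium (not isolated) | COc1cc([Li])cc(OCc2ccccc2)c1OCc1ccccc1 | intermediate
10 | lithium [3,4-bis(benzyloxy)-5-methoxyphenyl]triisopropoxyborate (not isolated) | [Li+].COc1cc([B-](OC(C)C)(OC(C)C)OC(C)C)cc(OCc2ccccc2)c1OCc1ccccc1 | intermediate
11 | [3,4-bis(benzyloxy)-5-methoxyphenyl]boronic acid | COc1cc(B(O)O)cc(OCc2ccccc2)c1OCc1ccccc1 | intermediate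
12 | (E)-1-[3,4-bis(benzyloxy)-5-methoxyphenyl]-4-[4-(benzyloxy)-3,5-dimethoxyphenyl]but-2-ene | COc1cc(C/C=C/Cc2cc(OC)c(OCc3ccccc3)c(OC)c2)cc(OCc2ccccc2)c1OCc1ccccc1 | intermediate
13 | bis(catecholato)diboron, 2,2'-bi(1,3,2-benzodioxaborole) | O1c2ccccc2OB1B1Oc2ccccc2O1 | starting material
14 | (2R,3R)-2,3-bis(1,3,2-benzodioxaborol-2-yl)-1-[3,4-bis(benzyloxy)-5-methoxyphenyl]-4-[4-(benzyloxy)-3,5-dimethoxyphenyl]butane (not isolated) | COc1cc(C[C@@H](B2Oc3ccccc3O2)[C@H](B2Oc3ccccc3O2)Cc2cc(OC)c(OCc3ccccc3)c(OC)c2)cc(OCc2ccccc2)c1OCc1ccccc1 | intermediate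
15 | dilithium (2R,3R)-bis[chloromethyl(catecholato)borate] of 14, each boron carrying C8 or C8', CH2Cl and catecholate (not isolated) | [Li+].[Li+].COc1cc(C[C@@H]([B-]2(CCl)Oc3ccccc3O2)[C@H]([B-]2(CCl)Oc3ccccc3O2)Cc2cc(OC)c(OCc3ccccc3)c(OC)c2)cc(OCc2ccccc2)c1OCc1ccccc1 | intermediate
16 | (2R,3R)-1,4-bis(1,3,2-benzodioxaborol-2-yl)-2-[3,4-bis(benzyloxy)-5-methoxybenzyl]-3-[4-(benzyloxy)-3,5-dimethoxybenzyl]butane (not isolated) | COc1cc(C[C@@H](CB2Oc3ccccc3O2)[C@H](CB2Oc3ccccc3O2)Cc2cc(OC)c(OCc3ccccc3)c(OC)c2)cc(OCc2ccccc2)c1OCc1ccccc1 | intermediate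
17 | (2R,3R)-2-[3,4-bis(benzyloxy)-5-methoxybenzyl]-3-[4-(benzyloxy)-3,5-dimethoxybenzyl]butane-1,4-diol | COc1cc(C[C@@H](CO)[C@H](CO)Cc2cc(OC)c(OCc3ccccc3)c(OC)c2)cc(OCc2ccccc2)c1OCc1ccccc1 | intermediate
18 | (2R,3R)-2-[3,4-bis(benzyloxy)-5-methoxybenzyl]-3-[4-(benzyloxy)-3,5-dimethoxybenzyl]butane-1,4-diyl dimethanesulfonate | COc1cc(C[C@@H](COS(C)(=O)=O)[C@H](COS(C)(=O)=O)Cc2cc(OC)c(OCc3ccccc3)c(OC)c2)cc(OCc2ccccc2)c1OCc1ccccc1 | intermediate
19 | (2R,3R)-1-[3,4-bis(benzyloxy)-5-methoxyphenyl]-4-[4-(benzyloxy)-3,5-dimethoxyphenyl]-2,3-dimethylbutane | COc1cc(C[C@@H](C)[C@H](C)Cc2cc(OC)c(OCc3ccccc3)c(OC)c2)cc(OCc2ccccc2)c1OCc1ccccc1 | intermediate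
20 | sauriol B, 5-[(2R,3R)-4-(4-hydroxy-3,5-dimethoxyphenyl)-2,3-dimethylbutyl]-3-methoxybenzene-1,2-diol | COc1cc(C[C@@H](C)[C@H](C)Cc2cc(OC)c(O)c(OC)c2)cc(O)c1O | target

Total step count: 10. Longest linear sequence: 8 steps (5 → 20 through steps 3, 4, 5, 6, 7, 8, 9 and 10). The ring B branch (steps 1 and 2) joins at step 6.

Steps most likely to fail

Risk 1, step 7 (key step). Three processes threaten it.
- β-Hydride elimination from the β-borylalkyl rhodium intermediate towards benzylic C7 or C7' may occur, with rhodium hydride-driven migration of the alkene into conjugation.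
- Facial selectivity may fall below that of simple dialkyl E-alkenes.
- Homologation may stop after only one of the two boron atoms.

The fallback sets out from 12 and returns at 17. It gives up absolute control in the addition and recovers it by resolution. Alkene 12 is diborated without a transition metal by methoxide-activated bis(pinacolato)diboron (B2pin2, Cs2CO3 cat., MeOH, THF, 70 °C). This is a stereospecific syn addition that cannot generate metal hydrides, and it should give the racemic threo 2,3-bis(pinacolboronate) F1, which is robust enough for chromatography. Double Matteson homologation (BrCH2Cl, n-BuLi, THF, −78 °C → rt, resubmitted if one boron lags) should give the racemic 1,4-bis(pinacolboronate) F2. Oxidation with NaOH/H2O2 then gives 17 together with its (2S,3S)-enantiomer F3, which is removed by preparative HPLC on a chiral stationary phase.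

Risk 2, step 6. Five processes threaten it.
- If transmetalation is slow, the η3-allylpalladium intermediate may lose a benzylic C7' hydrogen by β-hydride elimination.
- The aryl group may be delivered to the substituted allyl terminus.
- The electron-rich boronic acid may protodeboronate.
- Palladium hydride may move the product alkene.
- Z geometry may leak through and be carried into the erythro series in step 7.

The fallback sets out from 2 and 8 and returns at 12. It forms C7–C8 instead of ring A–C7 by an sp3–sp2 Suzuki–Miyaura coupling that involves no allylpalladium species. Cross-metathesis of 2 with vinylboronic acid pinacol ester (second-generation Grubbs catalyst, CH2Cl2, 40 °C) should give the (E)-alkenylboronate F4. Bromide 8 is lithiated to 9 as in step 5 and quenched with paraformaldehyde to give the benzylic alcohol F5. PBr3 (Et2O, 0 °C) converts this into the benzylic bromide F6. Coupling of F4 with F6 (PdCl2(dppf), Cs2CO3, THF–H2O, 60 °C) should give 12 with retention of the E geometry.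

Risk 3, step 9. Hydride may attack sulfur instead of carbon. This frees an alkoxide that displaces the neighbouring mesylate intramolecularly (cyclic ether formation). The second reduction may also remain incomplete.

The fallback sets out from 18 and returns at 19. It replaces polar hydride displacement by radical dehalogenation. Finkelstein exchange (NaI, acetone, reflux) should give the (2R,3R)-1,4-diiodide F7. Bu3SnH with AIBN (toluene, 80 °C) then reduces both C–I bonds through primary radicals at C9 and C9' that leave C8 and C8' untouched.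

Further compounds
F1 | step 7 | threo 2,3-bis(4,4,5,5-tetramethyl-1,3,2-dioxaborolan-2-yl)-1-[3,4-bis(benzyloxy)-5-methoxyphenyl]-4-[4-(benzyloxy)-3,5-dimethoxyphenyl]butane (racemate, R,R enantiomer drawn) | COc1cc(C[C@@H](B2OC(C)(C)C(C)(C)O2)[C@H](B2OC(C)(C)C(C)(C)O2)Cc2cc(OC)c(OCc3ccccc3)c(OC)c2)cc(OCc2ccccc2)c1OCc1ccccc1
F2 | step 7 | threo 1,4-bis(4,4,5,5-tetramethyl-1,3,2-dioxaborolan-2-yl)-2-[3,4-bis(benzyloxy)-5-methoxybenzyl]-3-[4-(benzyloxy)-3,5-dimethoxybenzyl]butane (racemate, R,R enantiomer drawn) | COc1cc(C[C@@H](CB2OC(C)(C)C(C)(C)O2)[C@H](CB2OC(C)(C)C(C)(C)O2)Cc2cc(OC)c(OCc3ccccc3)c(OC)c2)cc(OCc2ccccc2)c1OCc1ccccc1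
F3 | step 7 | (2S,3S)-2-[3,4-bis(benzyloxy)-5-methoxybenzyl]-3-[4-(benzyloxy)-3,5-dimethoxybenzyl]butane-1,4-diol | COc1cc(C[C@H](CO)[C@@H](CO)Cc2cc(OC)c(OCc3ccccc3)c(OC)c2)cc(OCc2ccccc2)c1OCc1ccccc1
F4 | step 6 | (E)-2-{3-[4-(benzyloxy)-3,5-dimethoxyphenyl]prop-1-en-1-yl}-4,4,5,5-tetramethyl-1,3,2-dioxaborolane | CC1(C)OB(/C=C/Cc2cc(OC)c(OCc3ccccc3)c(OC)c2)OC1(C)C
F5 | step 6 | [3,4-bis(benzyloxy)-5-methoxyphenyl]methanol | COc1cc(CO)cc(OCc2ccccc2)c1OCc1ccccc1
F6 | step 6 | 1,2-bis(benzyloxy)-5-(bromomethyl)-3-methoxybenzene | COc1cc(CBr)cc(OCc2ccccc2)c1OCc1ccccc1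
F7 | step 9 | (2R,3R)-2-[3,4-bis(benzyloxy)-5-methoxybenzyl]-3-[4-(benzyloxy)-3,5-dimethoxybenzyl]-1,4-diiodobutane | COc1cc(C[C@@H](CI)[C@H](CI)Cc2cc(OC)c(OCc3ccccc3)c(OC)c2)cc(OCc2ccccc2)c1OCc1ccccc1
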